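**Retrosynthetic overview**
1. Ring C (the quinone) is detached last at the ring B O–C(quinone) bond, giving phenol 20 and 6-bromothymoquinone 22 (addition–elimination).
2. The strategy rests on ring A (the terminal benzene): ether oxygen on C1, isopropyl on C2, H on C3, methoxy on C4 (para to the oxygen), methyl on C5, H on C6. C6–C1–C2–C3 are the four carbons of a 2-aryloxy-3-isopropylbuta-1,3-diene and C4–C5 the alkyne carbons of pent-3-yn-2-one, whose acetyl group is the latent C4 methoxy.
3. The hindered ring A–O–ring B bond is never made by aryl coupling: the ring B phenol oxygen is acylated, the ester is methylenated to diene 13, and ring A is grown on that oxygen by [4+2] cycloaddition and dehydrogenation.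
4. Rings B and C both come from thymol through 2-isopropyl-4-methoxy-5-methylphenol 3 (formylation, benzylation, Dakin oxidation for ring B; bromination, oxidative demethylation for ring C).
5. Ring order: rings B and C are carried as preformed rings; ring A is the only ring constructed (steps 10 and 11); ring C is attached in step 17.

Key step: step 10

Remark: the target has no stereocentre and no stereogenic double bond, so no stereocontrol is required; ring A is the terminal benzene, ring B the central benzene and ring C the quinone.

**Route**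

Step 1
Reactants: 1 thymol (2-isopropyl-5-methylphenol)
Product: 2 4-bromo-2-isopropyl-5-methylphenol
Conditions: NBS, MeCN, 0 °C to rt
Reagents that add atoms: N-bromosuccinimide, O=C1CCC(=O)N1Br
Why: Electrophilic aromatic bromination, in which the hydroxyl group directs to the free para position C4 in preference to the ortho position C6.

Step 2
Reactants: 2 4-bromo-2-isopropyl-5-methylphenol
Product: 3 2-isopropyl-4-methoxy-5-methylphenol
Conditions: NaOMe (25% in MeOH), CuBr (cat.), DMF, 110 °C
Reagents that add atoms: sodium methoxide, [Na+].[O-]C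
Why: Copper-catalysed Ullmann-type methoxylation of an aryl bromide, a reaction that tolerates a free phenol (as in the conversion of bromophenols to methoxyphenols) and replaces only the C–Br bond.

Step 3
Reactants: 3 2-isopropyl-4-methoxy-5-methylphenol
Product: 4 2-hydroxy-3-isopropyl-5-methoxy-6-methylbenzaldehyde
Conditions: MgCl2, Et3N, (CH2O)n, MeCN, reflux
Reagents that add atoms: paraformaldehyde (formaldehyde), C=O
Why: Magnesium-mediated ortho-formylation (Casnati–Skattebøl), in which the magnesium phenoxide delivers formaldehyde to the only free ortho position and a second formaldehyde oxidises the benzylic alkoxide by hydride transfer.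

Step 4
Reactants: 4 2-hydroxy-3-isopropyl-5-methoxy-6-methylbenzaldehyde
Product: 5 2-(benzyloxy)-3-isopropyl-5-methoxy-6-methylbenzaldehyde
Conditions: BnBr, K2CO3, DMF, 60 °C
Reagents that add atoms: benzyl bromide, BrCc1ccccc1
Why: Williamson etherification of the phenoxide with a reactive benzylic halide, which proceeds in DMF despite the flanking isopropyl and formyl groups.

Step 5
Reactants: 5 2-(benzyloxy)-3-isopropyl-5-methoxy-6-methylbenzaldehyde
Product: 7 2-(benzyloxy)-3-isopropyl-5-methoxy-6-methylphenol, via aryl formate 6 (not isolated)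
Conditions: mCPBA, CH2Cl2, rt; then K2CO3, MeOH, rt
Reagents that add atoms: meta-chloroperoxybenzoic acid, OOC(=O)c1cccc(Cl)c1
Why: Dakin-type Baeyer–Villiger oxidation, in which the electron-rich ortho-alkoxy aryl group migrates in preference to hydride and the resulting formate is cleaved by transesterification.

Step 6
Reactants: 8 diethyl isopropylmalonate
Product: 9 isopropylmalonic acid
Conditions: KOH, EtOH/H2O, reflux; then HCl (aq), 0 °C
Reagents that add atoms: potassium hydroxide, [K+].[OH-]
Why: Saponification of a malonic diester, with cold acidification to avoid premature decarboxylation.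

Step 7
Reactants: 9 isopropylmalonic acid
Product: 10 3-methyl-2-methylidenebutanoic acid (2-isopropylacrylic acid)
Conditions: (CH2O)n, Et2NH, EtOAc, reflux
Reagents that add atoms: paraformaldehyde (formaldehyde), C=O
Why: Mannich condensation followed by decarboxylative elimination of the amine, the standard α-methylenation of monosubstituted malonic acids.

Step 8
Reactants: 10 3-methyl-2-methylidenebutanoic acid; 7 2-(benzyloxy)-3-isopropyl-5-methoxy-6-methylphenol
Product: 12 2-(benzyloxy)-3-isopropyl-5-methoxy-6-methylphenyl 3-methyl-2-methylidenebutanoate, via 2-isopropylacryloyl chloride 11 (not isolated)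
Conditions: (COCl)2, DMF (cat.), CH2Cl2, 0 °C to rt; then 7, Et3N, DMAP (cat.), BHT, CH2Cl2, 0 °C to rt
Reagents that add atoms: none
Why: Acid chloride formation and DMAP-catalysed O-acylation, which attaches the first carbon of the future ring A to the hindered phenol oxygen through an easily formed acyl C–O bond.

Step 9
Reactants: 12 2-(benzyloxy)-3-isopropyl-5-methoxy-6-methylphenyl 3-methyl-2-methylidenebutanoate
Product: 13 2-(benzyloxy)-3-isopropyl-5-methoxy-6-methylphenyl 3-isopropylbuta-1,3-dien-2-yl ether
Conditions: Cp2TiMe2 (3 equiv), toluene/THF, 70 °C, dark; filtration through basic alumina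
Reagents that add atoms: dimethyltitanocene, [CH3-].[CH3-].[Ti+4].c1cc[cH-]c1.c1cc[cH-]c1
Why: Petasis methylenation, in which the titanium methylidene formed on heating adds [2+2] to the ester carbonyl and the oxatitanacyclobutane collapses to the enol ether, a reaction established for aryl esters and for acrylates.

Step 10
Reactants: 13 2-(benzyloxy)-3-isopropyl-5-methoxy-6-methylphenyl 3-isopropylbuta-1,3-dien-2-yl ether; 14 pent-3-yn-2-one
Product: 15 1-{4-[2-(benzyloxy)-3-isopropyl-5-methoxy-6-methylphenoxy]-5-isopropyl-2-methylcyclohexa-1,4-dien-1-yl}ethanone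
Conditions: 14 (3 equiv), BHT (cat.), toluene, 120 °C, sealed tube
Reagents that add atoms: none
Why: A thermal, normal-electron-demand Diels–Alder reaction should take place through a concerted but asynchronous transition state in which the s-cis diene 13, its HOMO raised by the aryloxy oxygen, forms one bond from the CH2 on the aryloxy-bearing carbon to the methyl-bearing alkyne carbon of 14 and one from the CH2 on the isopropyl-bearing carbon to the acetyl-bearing alkyne carbon. The closest known reaction type is the cycloaddition of 2-alkoxy- and 2-aryloxybuta-1,3-dienes, made by titanium methylenation of acrylates, with acetylenic ketones to give cyclohexa-1,4-dienes that are later dehydrogenated. Ring A is closed as a six-membered carbocycle in an intermolecular [4+2] mode, both new C–C bonds being formed in the same step. No stereocentre arises, because the two new sp3 carbons are CH2 groups. The selectivity needed is the para orientation (acetyl carbon 1,4 to the aryloxy carbon), and it is secured by the oxygen lone pair, which puts the largest HOMO coefficient on the CH2 next to the C–OAr carbon so that it pairs with the β-carbon of the ynone, the isopropyl group being the weaker donor. Excess ynone and BHT counter the low rate expected from the two bulky substituents on the diene core and suppress polymerisation.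

Step 11
Reactants: 15 1-{4-[2-(benzyloxy)-3-isopropyl-5-methoxy-6-methylphenoxy]-5-isopropyl-2-methylcyclohexa-1,4-dien-1-yl}ethanone
Product: 16 1-{4-[2-(benzyloxy)-3-isopropyl-5-methoxy-6-methylphenoxy]-5-isopropyl-2-methylphenyl}ethanone
Conditions: DDQ (1.1 equiv), toluene, rt
Reagents that add atoms: none
Why: DDQ dehydrogenation of a cyclohexa-1,4-diene by hydride abstraction from a doubly allylic CH2 and proton loss, driven by aromatisation and fast enough at room temperature to leave the benzyl ether untouched.

Step 12
Reactants: 16 1-{4-[2-(benzyloxy)-3-isopropyl-5-methoxy-6-methylphenoxy]-5-isopropyl-2-methylphenyl}ethanone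
Product: 18 4-[2-(benzyloxy)-3-isopropyl-5-methoxy-6-methylphenoxy]-5-isopropyl-2-methylphenol, via aryl acetate 17 (not isolated)
Conditions: mCPBA, TFA (cat.), CH2Cl2, 0 °C to rt; then K2CO3, MeOH, rt
Reagents that add atoms: meta-chloroperoxybenzoic acid, OOC(=O)c1cccc(Cl)c1
Why: Baeyer–Villiger oxidation of an aryl methyl ketone, in which the para-aryloxy, ortho-methyl aryl group migrates in preference to methyl, followed by methanolysis of the aryl acetate.

Step 13
Reactants: 18 4-[2-(benzyloxy)-3-isopropyl-5-methoxy-6-methylphenoxy]-5-isopropyl-2-methylphenol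
Product: 19 2-(benzyloxy)-1-isopropyl-3-(2-isopropyl-4-methoxy-5-methylphenoxy)-5-methoxy-4-methylbenzene
Conditions: MeI, K2CO3, DMF, rt
Reagents that add atoms: iodomethane, CI
Why: Williamson O-methylation of an unhindered phenoxide (flanked by H and methyl), which completes the substitution pattern of ring A.

Step 14
Reactants: 19 2-(benzyloxy)-1-isopropyl-3-(2-isopropyl-4-methoxy-5-methylphenoxy)-5-methoxy-4-methylbenzene
Product: 20 6-isopropyl-2-(2-isopropyl-4-methoxy-5-methylphenoxy)-4-methoxy-3-methylphenol
Conditions: H2 (1 atm), Pd/C, EtOAc/EtOH, rt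
Reagents that add atoms: none
Why: Catalytic hydrogenolysis of a benzyl aryl ether, to which the diaryl ether and the methyl ethers are inert.

Step 15
Reactants: 3 2-isopropyl-4-methoxy-5-methylphenol
Product: 21 2-bromo-6-isopropyl-4-methoxy-3-methylphenol
Conditions: NBS, CH2Cl2, −10 °C to 0 °C
Reagents that add atoms: N-bromosuccinimide, O=C1CCC(=O)N1Br
Why: Electrophilic aromatic bromination ortho to the free hydroxyl, the stronger director, at the site flanked by OH and methyl, which is less hindered than the one between methoxy and isopropyl.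

Step 16
Reactants: 21 2-bromo-6-isopropyl-4-methoxy-3-methylphenol
Product: 22 3-bromo-5-isopropyl-2-methylcyclohexa-2,5-diene-1,4-dione (6-bromothymoquinone)
Conditions: (NH4)2Ce(NO3)6, MeCN/H2O, 0 °C
Reagents that add atoms: water, O
Why: Oxidative demethylation of a para-methoxyphenol to the para-benzoquinone, in which two-electron oxidation is followed by attack of water at the methoxy-bearing carbon and loss of methanol.

Step 17
Reactants: 20 6-isopropyl-2-(2-isopropyl-4-methoxy-5-methylphenoxy)-4-methoxy-3-methylphenol; 22 3-bromo-5-isopropyl-2-methylcyclohexa-2,5-diene-1,4-dione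
Product: 23 5-isopropyl-3-[6-isopropyl-2-(2-isopropyl-4-methoxy-5-methylphenoxy)-4-methoxy-3-methylphenoxy]-2-methylcyclohexa-2,5-diene-1,4-dione (CNP0335608.0)
Conditions: Cs2CO3, MeCN, 0 °C to rt, argon
Reagents that add atoms: none
Why: Addition–elimination (vinylogous acyl substitution) on a bromoquinone, in which the phenoxide adds to the bromine-bearing carbon and bromide is expelled from the resulting enolate, so the aryloxy group takes the place of bromine.

**Compound list**
1 | thymol (2-isopropyl-5-methylphenol) | Cc1ccc(C(C)C)c(O)c1 | starting material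
2 | 4-bromo-2-isopropyl-5-methylphenol | Cc1cc(O)c(C(C)C)cc1Br | intermediate
3 | 2-isopropyl-4-methoxy-5-methylphenol | COc1cc(C(C)C)c(O)cc1C | intermediate
4 | 2-hydroxy-3-isopropyl-5-methoxy-6-methylbenzaldehyde | COc1cc(C(C)C)c(O)c(C=O)c1C | intermediate
5 | 2-(benzyloxy)-3-isopropyl-5-methoxy-6-methylbenzaldehyde | COc1cc(C(C)C)c(OCc2ccccc2)c(C=O)c1C | intermediate
6 | 2-(benzyloxy)-3-isopropyl-5-methoxy-6-methylphenyl formate | COc1cc(C(C)C)c(OCc2ccccc2)c(OC=O)c1C | intermediate
7 | 2-(benzyloxy)-3-isopropyl-5-methoxy-6-methylphenol | COc1cc(C(C)C)c(OCc2ccccc2)c(O)c1C | intermediate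
8 | diethyl isopropylmalonate | CCOC(=O)C(C(C)C)C(=O)OCC | starting material
9 | isopropylmalonic acid | CC(C)C(C(=O)O)C(=O)O | intermediate
10 | 3-methyl-2-methylidenebutanoic acid (2-isopropylacrylic acid) | C=C(C(C)C)C(=O)O | intermediate
11 | 3-methyl-2-methylidenebutanoyl chloride (2-isopropylacryloyl chloride) | C=C(C(C)C)C(=O)Cl | intermediate
12 | 2-(benzyloxy)-3-isopropyl-5-methoxy-6-methylphenyl 3-methyl-2-methylidenebutanoate | C=C(C(C)C)C(=O)Oc1c(C)c(OC)cc(C(C)C)c1OCc1ccccc1 | intermediate
13 | 2-(benzyloxy)-3-isopropyl-5-methoxy-6-methylphenyl 3-isopropylbuta-1,3-dien-2-yl ether | C=C(C(C)C)C(=C)Oc1c(C)c(OC)cc(C(C)C)c1OCc1ccccc1 | intermediate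
14 | pent-3-yn-2-one | CC#CC(C)=O | starting material
15 | 1-{4-[2-(benzyloxy)-3-isopropyl-5-methoxy-6-methylphenoxy]-5-isopropyl-2-methylcyclohexa-1,4-dien-1-yl}ethanone | CC(=O)C1=C(C)CC(Oc2c(C)c(OC)cc(C(C)C)c2OCc2ccccc2)=C(C(C)C)C1 | intermediate
16 | 1-{4-[2-(benzyloxy)-3-isopropyl-5-methoxy-6-methylphenoxy]-5-isopropyl-2-methylphenyl}ethanone | CC(=O)c1cc(C(C)C)c(Oc2c(C)c(OC)cc(C(C)C)c2OCc2ccccc2)cc1C | intermediate
17 | 4-[2-(benzyloxy)-3-isopropyl-5-methoxy-6-methylphenoxy]-5-isopropyl-2-methylphenyl acetate | CC(=O)Oc1cc(C(C)C)c(Oc2c(C)c(OC)cc(C(C)C)c2OCc2ccccc2)cc1C | intermediate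
18 | 4-[2-(benzyloxy)-3-isopropyl-5-methoxy-6-methylphenoxy]-5-isopropyl-2-methylphenol | Oc1cc(C(C)C)c(Oc2c(C)c(OC)cc(C(C)C)c2OCc2ccccc2)cc1C | intermediate
19 | 2-(benzyloxy)-1-isopropyl-3-(2-isopropyl-4-methoxy-5-methylphenoxy)-5-methoxy-4-methylbenzene | COc1cc(C(C)C)c(Oc2c(C)c(OC)cc(C(C)C)c2OCc2ccccc2)cc1C | intermediate
20 | 6-isopropyl-2-(2-isopropyl-4-methoxy-5-methylphenoxy)-4-methoxy-3-methylphenol | COc1cc(C(C)C)c(Oc2c(C)c(OC)cc(C(C)C)c2O)cc1C | intermediate
21 | 2-bromo-6-isopropyl-4-methoxy-3-methylphenol | COc1cc(C(C)C)c(O)c(Br)c1C | intermediate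
22 | 3-bromo-5-isopropyl-2-methylcyclohexa-2,5-diene-1,4-dione (6-bromothymoquinone) | CC1=C(Br)C(=O)C(C(C)C)=CC1=O | intermediate
23 | 5-isopropyl-3-[6-isopropyl-2-(2-isopropyl-4-methoxy-5-methylphenoxy)-4-methoxy-3-methylphenoxy]-2-methylcyclohexa-2,5-diene-1,4-dione (CNP0335608.0) | COc1cc(C(C)C)c(Oc2c(C)c(OC)cc(C(C)C)c2OC2=C(C)C(=O)C=C(C(C)C)C2=O)cc1C | target

**Totals**
Total step count: 17.
Longest linear sequence: 13 steps (steps 1, 2, 3, 4, 5, 8, 9, 10, 11, 12, 13, 14, 17).

**Steps most likely to fail**

Step 10 (cycloaddition). The diene core carries an isopropyl group and a 2,6-disubstituted aryloxy group on adjacent carbons, so the s-cis conformer may be poorly populated and the cycloaddition slow. At the temperature then needed the dienyl ether may polymerise or hydrolyse. The para preference may also be eroded, because the isopropyl donor opposes the aryloxy donor. The fallback gives up the cycloaddition and makes the ring A–O–ring B bond by aryl coupling; it sets out from 7 and comes back to the route at 19. Commercial carvacrol methyl ether (5-isopropyl-2-methylanisole, COc1cc(C(C)C)ccc1C) would be brominated para to the methoxy group with NBS in MeCN to give 1-bromo-2-isopropyl-4-methoxy-5-methylbenzene F1. F1 would then be joined to phenol 7 in an Ullmann diaryl ether synthesis (CuI, 2,2,6,6-tetramethylheptane-3,5-dione, Cs2CO3, NMP, 120 °C) to give 19 directly. Steps 8 to 13 would then not be needed.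

Step 9 (methylenation). The ester carbonyl is hindered and conjugated, so methylenation may stall. The oxatitanacyclobutane may fragment with loss of the aryloxide instead of the titanium oxide, and the acid-sensitive dienyl ether may hydrolyse during isolation. The fallback builds the diene from a ketone instead of an ester; it sets out from 7 and comes back at 13. Phenol 7 would be alkylated with 1-bromo-3-methylbutan-2-one (K2CO3, acetone) to give 1-[2-(benzyloxy)-3-isopropyl-5-methoxy-6-methylphenoxy]-3-methylbutan-2-one F2. Its aryloxy-bearing CH2 would be methylenated by a Mannich condensation–elimination ((CH2O)n, diisopropylammonium trifluoroacetate, THF, reflux) to give 2-[2-(benzyloxy)-3-isopropyl-5-methoxy-6-methylphenoxy]-4-methylpent-1-en-3-one F3. Wittig methylenation of the ketone of F3 (Ph3P=CH2, THF, 0 °C) would give diene 13.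

Step 17 (quinone coupling). The phenoxide of 20 is electron-rich and flanked by isopropyl and aryloxy groups, so electron transfer to the quinone may outrun substitution, giving redox products. Attack at the unsubstituted quinone carbon, or base-induced decomposition of the bromoquinone, may also compete. The fallback couples ring C in its reduced, protected form and oxidises at the end; it sets out from 21 and 20 and comes back at 23. Phenol 21 would be benzylated (BnBr, K2CO3, DMF) to give 2-(benzyloxy)-3-bromo-1-isopropyl-5-methoxy-4-methylbenzene F4. Ullmann coupling of F4 with 20 (CuI, 2,2,6,6-tetramethylheptane-3,5-dione, Cs2CO3, NMP, 120 °C) would give the benzyl-protected triaryl diether F5. Hydrogenolysis (H2, Pd/C) would free the ring C para-methoxyphenol F6. This is the only free phenol in the molecule, so PhI(OAc)2 in MeCN/H2O at 0 °C should oxidise it alone, with loss of methanol, to quinone 23.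

**Further compounds**
F1 | step 10 | 1-bromo-2-isopropyl-4-methoxy-5-methylbenzene | COc1cc(C(C)C)c(Br)cc1C
F2 | step 9 | 1-[2-(benzyloxy)-3-isopropyl-5-methoxy-6-methylphenoxy]-3-methylbutan-2-one | CC(C)C(=O)COc1c(C)c(OC)cc(C(C)C)c1OCc1ccccc1
F3 | step 9 | 2-[2-(benzyloxy)-3-isopropyl-5-methoxy-6-methylphenoxy]-4-methylpent-1-en-3-one | C=C(Oc1c(C)c(OC)cc(C(C)C)c1OCc1ccccc1)C(=O)C(C)C
F4 | step 17 | 2-(benzyloxy)-3-bromo-1-isopropyl-5-methoxy-4-methylbenzene | COc1cc(C(C)C)c(OCc2ccccc2)c(Br)c1C
F5 | step 17 | 2-(benzyloxy)-1-isopropyl-3-[6-isopropyl-2-(2-isopropyl-4-methoxy-5-methylphenoxy)-4-methoxy-3-methylphenoxy]-5-methoxy-4-methylbenzene | COc1cc(C(C)C)c(Oc2c(C)c(OC)cc(C(C)C)c2Oc2c(C)c(OC)cc(C(C)C)c2OCc2ccccc2)cc1C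
F6 | step 17 | 6-isopropyl-2-[6-isopropyl-2-(2-isopropyl-4-methoxy-5-methylphenoxy)-4-methoxy-3-methylphenoxy]-4-methoxy-3-methylphenol | COc1cc(C(C)C)c(Oc2c(C)c(OC)cc(C(C)C)c2Oc2c(C)c(OC)cc(C(C)C)c2O)cc1C
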